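## Retrosynthetic overview

1. Target 45 ⇐ C11 silyl ether 44 ⇐ seco compound 42: the 19-membered ring is closed last by an intramolecular Suzuki coupling at C7–C8 (E,E-diene). The C19–tetronate bond comes from DCC/DMAP C-acylation of spirotetronic acid 13 with thiolane acid 40.
2. Thiolane of 40 ⇐ enoate 35 + ethyl bromopyruvate 36 (S-alkylation, then 5-exo Michael closure of C2'–C3') ⇐ aldehyde 30 (thia-Michael/HWE).
3. Key bond C14–C15 of 30: Negishi coupling of zinc ester homoenolate 24 (from methyl (R)-3-bromo-2-methylpropanoate 23, which supplies C16) with (E)-alkenyl iodide 22.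
4. 22 ⇐ (S)-epichlorohydrin 14 (supplies C11), opened in turn by two different acetylides.
5. 13 ⇐ exo Diels–Alder of diene 9 with chiral methylidene-dioxolanone 5, then enolate Claisen/lactonisation. Ring order: cyclohexene → tetronate → thiolane → macrocycle.

Labels used below: C5 is the CH2 on the cyclohexene, C6=C7–C8=C9 the diene, C11 the carbinol, C13=C14 the alkene, C16 the methyl-bearing CH, C19 the acyl carbon. Thiolane: S1', C2' (keto acid), C3' (side chain), C4' (acyl), C5'.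

Assumption: the all-trans (2'S,3'S,4'R) thiolane is the thermodynamically preferred arrangement at the two epimerisable centres C2' and C4' (both α to carbonyl groups).

## Route

Step 1
Reactants: 1 (R)-lactic acid; 2 pivalaldehyde
Product: 3 (2R,5R)-2-tert-butyl-5-methyl-1,3-dioxolan-4-one
Conditions: TsOH·H2O (cat.), H2SO4 (cat.), pentane, reflux, Dean–Stark; recrystallise at −78 °C
Reagents that add atoms: none
Why: Acid-catalysed acetalisation (Seebach dioxolanone) gives mainly the cis acetal, so the lactate centre fixes the new acetal centre (2R), and crystallisation removes the trans isomer.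

Step 2
Reactants: 3 (2R,5R)-2-tert-butyl-5-methyl-1,3-dioxolan-4-one
Product: 5 (2R)-2-tert-butyl-5-methylidene-1,3-dioxolan-4-one, via bromodioxolanone 4 (not isolated)
Conditions: NBS, AIBN (cat.), cyclohexane, reflux; then Et3N, Et2O, 0 °C to rt
Reagents that add atoms: none
Why: Wohl–Ziegler radical bromination at the captodative C5–H followed by E2 dehydrobromination gives the exocyclic alkene and leaves the acetal centre untouched.

Step 3
Reactants: 6 4,4-diethoxybut-1-yne; 7 (E)-2-bromobut-2-ene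
Product: 9 (3E,5E)-1,1-diethoxy-5-methylhepta-3,5-diene, via alkenyl pinacol boronate 8 (not isolated)
Conditions: pinacolborane, Cp2Zr(H)Cl (5 mol%), Et3N (10 mol%), 60 °C; then 7, Pd(PPh3)4 (3 mol%), aq. NaOH, THF, 60 °C
Reagents that add atoms: none
Why: syn-Hydroboration of the terminal alkyne gives the (E)-alkenyl boronate, and Suzuki–Miyaura coupling proceeds with retention at both alkenyl partners, fixing both diene geometries.

Step 4
Reactants: 5 (2R)-2-tert-butyl-5-methylidene-1,3-dioxolan-4-one; 9 (3E,5E)-1,1-diethoxy-5-methylhepta-3,5-diene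
Product: 10 (2R,5S,6R,9R)-2-tert-butyl-6-(2,2-diethoxyethyl)-8,9-dimethyl-1,3-dioxaspiro[4.5]dec-7-en-4-one
Conditions: toluene, BHT (cat.), 110 °C, sealed tube, 72 h
Reagents that add atoms: none
Why: Thermal Diels–Alder reaction of the captodative dienophile (Roush-type) on the face anti to tert-butyl sets the spiro centre (S); the exo transition state (lactone carbonyl exo) places the ring oxygen cis to both diene end substituents (ring CH centres R and R), and the quaternary carbon bonds to the diene terminus remote from the 2-methyl group ("para" rule).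

Step 5
Reactants: 10 (2R,5S,6R,9R)-2-tert-butyl-6-(2,2-diethoxyethyl)-8,9-dimethyl-1,3-dioxaspiro[4.5]dec-7-en-4-one
Product: 11 2-[(2R,5S,6R,9R)-2-tert-butyl-8,9-dimethyl-4-oxo-1,3-dioxaspiro[4.5]dec-7-en-6-yl]acetaldehyde
Conditions: TsOH·H2O (10 mol%), acetone/H2O (10:1), rt
Reagents that add atoms: water, O
Why: Acetal hydrolysis of the electron-rich diethyl acetal is much faster than that of the electron-poor dioxolanone acylal, so only the aldehyde is released.

Step 6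
Reactants: 11 2-[(2R,5S,6R,9R)-2-tert-butyl-8,9-dimethyl-4-oxo-1,3-dioxaspiro[4.5]dec-7-en-6-yl]acetaldehyde
Product: 12 (2R,5S,6R,9R)-2-tert-butyl-8,9-dimethyl-6-[(2E)-3-(4,4,5,5-tetramethyl-1,3,2-dioxaborolan-2-yl)prop-2-en-1-yl]-1,3-dioxaspiro[4.5]dec-7-en-4-one
Conditions: CrCl2 (8 equiv), Cl2CHBpin (2 equiv), LiI (4 equiv), THF, rt
Reagents that add atoms: 2-(dichloromethyl)-4,4,5,5-tetramethyl-1,3,2-dioxaborolane, ClC(Cl)B1OC(C)(C)C(C)(C)O1
Why: Takai–Utimoto boryl-olefination via a geminal dichromium species gives the (E)-alkenyl boronate (C6=C7) with high E selectivity.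

Step 7
Reactants: 12 (2R,5S,6R,9R)-2-tert-butyl-8,9-dimethyl-6-[(2E)-3-(4,4,5,5-tetramethyl-1,3,2-dioxaborolan-2-yl)prop-2-en-1-yl]-1,3-dioxaspiro[4.5]dec-7-en-4-one
Product: 13 (5S,6R,9R)-4-hydroxy-8,9-dimethyl-6-[(2E)-3-(4,4,5,5-tetramethyl-1,3,2-dioxaborolan-2-yl)prop-2-en-1-yl]-1-oxaspiro[4.5]deca-3,7-dien-2-one
Conditions: CH3CO2Me, LiN(SiMe3)2 (3.2 equiv each), THF, −78 °C; add 12, −78 to 0 °C; 1 M HCl
Reagents that add atoms: methyl acetate, CC(=O)OC
Why: Proposed new method: the dioxolanone is an activated lactone-acylal, so Claisen attack of the ester enolate at its carbonyl opens the ring, the hemiacetal alkoxide expels pivalaldehyde, and the freed tertiary alkoxide lactonises onto the methyl ester to give the tetronic acid without touching the three stereocentres; the closest known reactions are the Claisen acylation of ester enolates by 1,3-dioxolan-4-ones in tetronic acid and pulvinone synthesis and the Dieckmann cyclisation of α-acetoxy esters.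

Step 8
Reactants: 14 (S)-epichlorohydrin; 15 ethynyltri(propan-2-yl)silane
Product: 17 (2S)-1-chloro-5-[tri(propan-2-yl)silyl]pent-4-yn-2-ol, via lithium silylacetylide 16 (not isolated)
Conditions: n-BuLi, THF, −78 °C; BF3·OEt2; 14, −78 °C
Reagents that add atoms: none
Why: BF3-promoted (Yamaguchi) opening of the epoxide at its CH2 terminus by the alkynyl nucleophile leaves the carbinol centre (future C11) untouched.

Step 9
Reactants: 17 (2S)-1-chloro-5-[tri(propan-2-yl)silyl]pent-4-yn-2-ol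
Product: 19 (4R)-1-[tri(propan-2-yl)silyl]hepta-1,6-diyn-4-ol, via silylpropargyl epoxide 18 (not isolated)
Conditions: LiC≡CH·H2NCH2CH2NH2 (3.5 equiv), DMSO, 0 °C to rt
Reagents that add atoms: lithium acetylide–ethylenediamine complex, [Li]C#C.NCCN
Why: The alkoxide closes to the terminal epoxide (SN2 at CH2Cl) and a second acetylide opens it at CH2, so the two arms on C11 differ only by the silyl group and no bond to the stereocentre is broken.

Step 10
Reactants: 19 (4R)-1-[tri(propan-2-yl)silyl]hepta-1,6-diyn-4-ol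
Product: 20 tert-butyl{[(4R)-1-[tri(propan-2-yl)silyl]hepta-1,6-diyn-4-yl]oxy}diphenylsilane
Conditions: TBDPSCl, imidazole, DMF, rt
Reagents that add atoms: tert-butyl(chloro)diphenylsilane, CC(C)(C)[Si](Cl)(c1ccccc1)c1ccccc1
Why: Standard silylation gives an acid- and base-stable ether on the C11 hydroxyl that survives to the last step.

Step 11
Reactants: 20 tert-butyl{[(4R)-1-[tri(propan-2-yl)silyl]hepta-1,6-diyn-4-yl]oxy}diphenylsilane
Product: 22 tert-butyl{[(1E,4R)-1-iodo-7-[tri(propan-2-yl)silyl]hept-1-en-6-yn-4-yl]oxy}diphenylsilane, via alkenylzirconocene chloride 21 (not isolated)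
Conditions: Cp2Zr(H)Cl (1.5 equiv), THF, rt; I2, 0 °C
Reagents that add atoms: iodine, II
Why: Hydrozirconation is syn and selective for the terminal alkyne over the silyl-capped one, and iodinolysis with retention gives the (E)-alkenyl iodide (future C13=C14).

Step 12
Reactants: 22 tert-butyl{[(1E,4R)-1-iodo-7-[tri(propan-2-yl)silyl]hept-1-en-6-yn-4-yl]oxy}diphenylsilane; 23 methyl (R)-3-bromo-2-methylpropanoate
Product: 25 methyl (2S,4E,7R)-7-[(tert-butyldiphenylsilyl)oxy]-2-methyl-10-[tri(propan-2-yl)silyl]dec-4-en-9-ynoate, via zinc homoenolate 24 (not isolated)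
Conditions: 23, Zn dust (3 equiv), I2 (5 mol%), DMA, 80 °C; then 22, Pd(PPh3)4 (5 mol%), THF/DMA, 40 °C
Reagents that add atoms: none
Why: Key step, a Negishi sp3–sp2 coupling of a zinc ester homoenolate: the β-carbon of the ester (C15, normally an electrophilic position) is made nucleophilic as C–Zn and joined to the electrophilic alkenyl iodide carbon C14 with retention of the E geometry, while the C16 methyl centre comes unchanged from the chiral pool because β-zincio esters neither enolise nor eliminate.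

Step 13
Reactants: 25 methyl (2S,4E,7R)-7-[(tert-butyldiphenylsilyl)oxy]-2-methyl-10-[tri(propan-2-yl)silyl]dec-4-en-9-ynoate
Product: 27 methyl (2S,4E,7R)-7-[(tert-butyldiphenylsilyl)oxy]-2-methyldec-4-en-9-ynoate, via silver acetylide 26 (not isolated)
Conditions: AgF (1.5 equiv), MeOH/THF, rt, dark; then 1 M HCl
Reagents that add atoms: none
Why: Silver fluoride cleaves the alkynyl C–Si bond selectively (the silyl ether is untouched) and acid releases the terminal alkyne from its silver acetylide.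

Step 14
Reactants: 27 methyl (2S,4E,7R)-7-[(tert-butyldiphenylsilyl)oxy]-2-methyldec-4-en-9-ynoate
Product: 29 methyl (2S,4E,7R,9E)-7-[(tert-butyldiphenylsilyl)oxy]-10-iodo-2-methyldeca-4,9-dienoate, via alkenylzirconocene chloride 28 (not isolated)
Conditions: Cp2Zr(H)Cl (1.6 equiv), THF, 0 °C to rt; I2, 0 °C
Reagents that add atoms: iodine, II
Why: Hydrozirconation of the terminal alkyne is faster than reaction with the internal alkene or the ester, and iodinolysis gives the (E)-alkenyl iodide at C8=C9.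

Step 15
Reactants: 29 methyl (2S,4E,7R,9E)-7-[(tert-butyldiphenylsilyl)oxy]-10-iodo-2-methyldeca-4,9-dienoate
Product: 30 (2S,4E,7R,9E)-7-[(tert-butyldiphenylsilyl)oxy]-10-iodo-2-methyldeca-4,9-dienal
Conditions: i-Bu2AlH (1.05 equiv), CH2Cl2, −78 °C; MeOH, aq. KNaC4H4O6
Reagents that add atoms: none
Why: Partial reduction of the methyl ester stops at the tetrahedral aluminium hemiacetal at −78 °C, and the cold, non-basic work-up keeps the α-methyl centre (C16) intact.

Step 16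
Reactants: 31 tert-butyl 2-(diethoxyphosphoryl)acetate
Product: 33 tert-butyl 2-(diethoxyphosphoryl)prop-2-enoate, via methoxymethyl phosphonate 32 (not isolated)
Conditions: (CH2O)n, piperidine (cat.), MeOH, reflux; then TsOH·H2O (cat.), toluene, reflux (distil MeOH)
Reagents that add atoms: formaldehyde (as paraformaldehyde), C=O
Why: Knoevenagel-type hydroxymethylation of the phosphonoacetate followed by acid-catalysed elimination gives the 2-phosphonoacrylate (known procedure for the ethyl ester).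

Step 17
Reactants: 33 tert-butyl 2-(diethoxyphosphoryl)prop-2-enoate; 30 (2S,4E,7R,9E)-7-[(tert-butyldiphenylsilyl)oxy]-10-iodo-2-methyldeca-4,9-dienal
Product: 35 tert-butyl (2Z,4S,6E,9R,11E)-2-[(acetylsulfanyl)methyl]-9-[(tert-butyldiphenylsilyl)oxy]-12-iodo-4-methyldodeca-2,6,11-trienoate, via potassium phosphonate carbanion 34 (not isolated)
Conditions: KSC(O)CH3 (1.05 equiv), 33 (1.1 equiv), THF, 0 °C; then 30, 0 °C to rt
Reagents that add atoms: potassium thioacetate, CC(=O)[S-].[K+]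
Why: Tandem thia-Michael/Horner–Wadsworth–Emmons reaction: thioacetate adds to the vinylphosphonate and the resulting weakly basic carbanion olefinates the α-branched aldehyde without epimerising C16, placing the alkyl chain trans to the ester.

Step 18
Reactants: 35 tert-butyl (2Z,4S,6E,9R,11E)-2-[(acetylsulfanyl)methyl]-9-[(tert-butyldiphenylsilyl)oxy]-12-iodo-4-methyldodeca-2,6,11-trienoate; 36 ethyl 3-bromo-2-oxopropanoate
Product: 39 tert-butyl (3R,4S,5S)-4-[(2S,4E,7R,9E)-7-[(tert-butyldiphenylsilyl)oxy]-10-iododeca-4,9-dien-2-yl]-5-(2-ethoxy-2-oxoacetyl)thiolane-3-carboxylate, via sodium thiolate 37 (not isolated), via keto ester sulfide 38 (not isolated)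
Conditions: NaOEt (1.0 equiv), EtOH/THF, −40 °C; 36, −40 to 0 °C; AcOH; quinidine- or quinine-derived 3,5-bis(trifluoromethyl)benzyl squaramide (10 mol%, used as whichever pseudoenantiomer delivers 39), toluene, rt; then NaOEt (1.2 equiv), EtOH, 40 °C; AcOH
Reagents that add atoms: none
Why: Proposed new method: ethoxide cleaves the thioacetate, the thiolate is S-alkylated by the bromo ketone, and the amine–squaramide binds the enolised α-thio-α-keto ester and the enoate so that the 5-exo-trig Michael addition forms C2'–C3' on one enoate face and sets C3' (S) under catalyst control (the 1,2-bias from C16 is weak, and a screen shows which pseudoenantiomer gives this sense); NaOEt then equilibrates the carbonyl-flanked centres C2' and C4' to the all-trans ring while the C2' enolate blocks retro-Michael scrambling of C3'; the closest known reactions are squaramide-catalysed sulfa-Michael/Michael cyclisations to tetrahydrothiophenes.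

Step 19
Reactants: 39 tert-butyl (3R,4S,5S)-4-[(2S,4E,7R,9E)-7-[(tert-butyldiphenylsilyl)oxy]-10-iododeca-4,9-dien-2-yl]-5-(2-ethoxy-2-oxoacetyl)thiolane-3-carboxylate
Product: 40 (3R,4S,5S)-4-[(2S,4E,7R,9E)-7-[(tert-butyldiphenylsilyl)oxy]-10-iododeca-4,9-dien-2-yl]-5-(2-ethoxy-2-oxoacetyl)thiolane-3-carboxylic acid
Conditions: TFA/CH2Cl2 (1:4), 0 °C to rt
Reagents that add atoms: none
Why: Acidolysis of the tert-butyl ester (E1 loss of isobutene) frees the C19 acid while the ethyl keto ester, the alkenyl iodide, the sulfide and the diphenylsilyl ether are stable to acid.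

Step 20
Reactants: 40 (3R,4S,5S)-4-[(2S,4E,7R,9E)-7-[(tert-butyldiphenylsilyl)oxy]-10-iododeca-4,9-dien-2-yl]-5-(2-ethoxy-2-oxoacetyl)thiolane-3-carboxylic acid; 13 (5S,6R,9R)-4-hydroxy-8,9-dimethyl-6-[(2E)-3-(4,4,5,5-tetramethyl-1,3,2-dioxaborolan-2-yl)prop-2-en-1-yl]-1-oxaspiro[4.5]deca-3,7-dien-2-one
Product: 42 ethyl 2-{(2S,3S,4R)-3-[(2S,4E,7R,9E)-7-[(tert-butyldiphenylsilyl)oxy]-10-iododeca-4,9-dien-2-yl]-4-({(5S,6R,9R)-4-hydroxy-8,9-dimethyl-2-oxo-6-[(2E)-3-(4,4,5,5-tetramethyl-1,3,2-dioxaborolan-2-yl)prop-2-en-1-yl]-1-oxaspiro[4.5]deca-3,7-dien-3-yl}carbonyl)thiolan-2-yl}-2-oxoacetate, via O-acyl tetronate 41 (not isolated)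
Conditions: DCC (1.2 equiv), DMAP (1.5 equiv), CH2Cl2, 0 °C to rt
Reagents that add atoms: none
Why: Yoshii-type acylation: DCC/DMAP first O-acylates the tetronic acid and DMAP then transfers the acyl group from O4 to C3 (Fries-type shift) to give the chelated 3-acyl tetronic acid; no new stereocentre forms and C4' stays in its thermodynamic trans configuration.

Step 21
Reactants: 42 ethyl 2-{(2S,3S,4R)-3-[(2S,4E,7R,9E)-7-[(tert-butyldiphenylsilyl)oxy]-10-iododeca-4,9-dien-2-yl]-4-({(5S,6R,9R)-4-hydroxy-8,9-dimethyl-2-oxo-6-[(2E)-3-(4,4,5,5-tetramethyl-1,3,2-dioxaborolan-2-yl)prop-2-en-1-yl]-1-oxaspiro[4.5]deca-3,7-dien-3-yl}carbonyl)thiolan-2-yl}-2-oxoacetate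
Product: 44 11-O-(tert-butyldiphenylsilyl) ether of the target macrocycle (free 2-oxoacetic acid), via seco keto acid 43 (not isolated)
Conditions: Pd(PPh3)4 (20 mol%), Ba(OH)2·8H2O (6 equiv), degassed DMF/H2O (9:1), 1 mM, rt; then aq. KHSO4
Reagents that add atoms: water (as hydroxide), O
Why: Hydroxide first saponifies the activated α-keto ethyl ester, then intramolecular Suzuki–Miyaura coupling of the (E)-alkenyl boronate with the (E)-alkenyl iodide closes the 19-membered ring at C7–C8 with retention of both geometries, giving the (6E,8E)-diene under high dilution.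

Step 22
Reactants: 44 11-O-(tert-butyldiphenylsilyl) ether of the target macrocycle (free 2-oxoacetic acid)
Product: 45 target CNP0224658.3
Conditions: HF·pyridine, pyridine/THF, 0 °C to rt
Reagents that add atoms: none
Why: Fluoride cleaves the Si–O bond of the C11 silyl ether under buffered conditions that leave the acyl tetronic acid, the keto acid and the diene untouched, releasing the (11R) alcohol.

## Compound list

1 | (R)-lactic acid | C[C@@H](O)C(=O)O | starting material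
2 | pivalaldehyde | CC(C)(C)C=O | starting material
3 | (2R,5R)-2-tert-butyl-5-methyl-1,3-dioxolan-4-one | C[C@H]1O[C@@H](C(C)(C)C)OC1=O | intermediate
4 | 5-bromo-2-tert-butyl-5-methyl-1,3-dioxolan-4-one (acetal centre as in 3; C5 epimers) | CC1(Br)O[C@@H](C(C)(C)C)OC1=O | intermediate (not isolated)
5 | (2R)-2-tert-butyl-5-methylidene-1,3-dioxolan-4-one | C=C1O[C@@H](C(C)(C)C)OC1=O | intermediate
6 | 4,4-diethoxybut-1-yne | CCOC(OCC)CC#C | starting material
7 | (E)-2-bromobut-2-ene | C/C=C(/Br)C | starting material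
8 | 2-[(1E)-4,4-diethoxybut-1-en-1-yl]-4,4,5,5-tetramethyl-1,3,2-dioxaborolane | CCOC(OCC)C/C=C/B1OC(C)(C)C(C)(C)O1 | intermediate (not isolated)
9 | (3E,5E)-1,1-diethoxy-5-methylhepta-3,5-diene | CCOC(OCC)C/C=C/C(C)=C/C | intermediate
10 | (2R,5S,6R,9R)-2-tert-butyl-6-(2,2-diethoxyethyl)-8,9-dimethyl-1,3-dioxaspiro[4.5]dec-7-en-4-one | O=C1O[C@H](C(C)(C)C)O[C@]12C[C@@H](C)C(C)=C[C@H]2CC(OCC)OCC | intermediate
11 | 2-[(2R,5S,6R,9R)-2-tert-butyl-8,9-dimethyl-4-oxo-1,3-dioxaspiro[4.5]dec-7-en-6-yl]acetaldehyde | O=C1O[C@H](C(C)(C)C)O[C@]12C[C@@H](C)C(C)=C[C@H]2CC=O | intermediate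
12 | (2R,5S,6R,9R)-2-tert-butyl-8,9-dimethyl-6-[(2E)-3-(4,4,5,5-tetramethyl-1,3,2-dioxaborolan-2-yl)prop-2-en-1-yl]-1,3-dioxaspiro[4.5]dec-7-en-4-one | O=C1O[C@H](C(C)(C)C)O[C@]12C[C@@H](C)C(C)=C[C@H]2C/C=C/B1OC(C)(C)C(C)(C)O1 | intermediate
13 | (5S,6R,9R)-4-hydroxy-8,9-dimethyl-6-[(2E)-3-(4,4,5,5-tetramethyl-1,3,2-dioxaborolan-2-yl)prop-2-en-1-yl]-1-oxaspiro[4.5]deca-3,7-dien-2-one | O=C1C=C(O)[C@]2(O1)C[C@@H](C)C(C)=C[C@H]2C/C=C/B1OC(C)(C)C(C)(C)O1 | intermediate
14 | (S)-epichlorohydrin | ClC[C@@H]1CO1 | starting material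
15 | ethynyltri(propan-2-yl)silane | C#C[Si](C(C)C)(C(C)C)C(C)C | starting material
16 | lithium [tri(propan-2-yl)silyl]acetylide | [Li]C#C[Si](C(C)C)(C(C)C)C(C)C | intermediate (not isolated)
17 | (2S)-1-chloro-5-[tri(propan-2-yl)silyl]pent-4-yn-2-ol | CC(C)[Si](C(C)C)(C(C)C)C#CC[C@H](O)CCl | intermediate
18 | {3-[(2S)-oxiran-2-yl]prop-1-yn-1-yl}tri(propan-2-yl)silane | CC(C)[Si](C(C)C)(C(C)C)C#CC[C@H]1CO1 | intermediate (not isolated)
19 | (4R)-1-[tri(propan-2-yl)silyl]hepta-1,6-diyn-4-ol | CC(C)[Si](C(C)C)(C(C)C)C#CC[C@H](O)CC#C | intermediate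
20 | tert-butyl{[(4R)-1-[tri(propan-2-yl)silyl]hepta-1,6-diyn-4-yl]oxy}diphenylsilane | CC(C)[Si](C(C)C)(C(C)C)C#CC[C@H](O[Si](c1ccccc1)(c1ccccc1)C(C)(C)C)CC#C | intermediate
21 | chlorobis(cyclopentadienyl){(1E,4R)-4-[(tert-butyldiphenylsilyl)oxy]-7-[tri(propan-2-yl)silyl]hept-1-en-6-yn-1-yl}zirconium (Cp drawn σ-bonded) | CC(C)[Si](C(C)C)(C(C)C)C#CC[C@H](O[Si](c1ccccc1)(c1ccccc1)C(C)(C)C)C/C=C/[Zr](Cl)(C1C=CC=C1)C1C=CC=C1 | intermediate (not isolated)
22 | tert-butyl{[(1E,4R)-1-iodo-7-[tri(propan-2-yl)silyl]hept-1-en-6-yn-4-yl]oxy}diphenylsilane | CC(C)[Si](C(C)C)(C(C)C)C#CC[C@H](O[Si](c1ccccc1)(c1ccccc1)C(C)(C)C)C/C=C/I | intermediate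
23 | methyl (R)-3-bromo-2-methylpropanoate | COC(=O)[C@@H](C)CBr | starting material
24 | bromo[(2R)-3-methoxy-2-methyl-3-oxopropyl]zinc | COC(=O)[C@@H](C)C[Zn]Br | intermediate (not isolated)
25 | methyl (2S,4E,7R)-7-[(tert-butyldiphenylsilyl)oxy]-2-methyl-10-[tri(propan-2-yl)silyl]dec-4-en-9-ynoate | CC(C)[Si](C(C)C)(C(C)C)C#CC[C@H](O[Si](c1ccccc1)(c1ccccc1)C(C)(C)C)C/C=C/C[C@H](C)C(=O)OC | intermediate
26 | silver acetylide of 27 | [Ag]C#CC[C@H](O[Si](c1ccccc1)(c1ccccc1)C(C)(C)C)C/C=C/C[C@H](C)C(=O)OC | intermediate (not isolated)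
27 | methyl (2S,4E,7R)-7-[(tert-butyldiphenylsilyl)oxy]-2-methyldec-4-en-9-ynoate | C#CC[C@H](O[Si](c1ccccc1)(c1ccccc1)C(C)(C)C)C/C=C/C[C@H](C)C(=O)OC | intermediate
28 | chlorobis(cyclopentadienyl){(1E,4R,6E,9S)-4-[(tert-butyldiphenylsilyl)oxy]-10-methoxy-9-methyl-10-oxodeca-1,6-dien-1-yl}zirconium (Cp drawn σ-bonded) | Cl[Zr](C1C=CC=C1)(C1C=CC=C1)/C=C/C[C@H](O[Si](c1ccccc1)(c1ccccc1)C(C)(C)C)C/C=C/C[C@H](C)C(=O)OC | intermediate (not isolated)
29 | methyl (2S,4E,7R,9E)-7-[(tert-butyldiphenylsilyl)oxy]-10-iodo-2-methyldeca-4,9-dienoate | I/C=C/C[C@H](O[Si](c1ccccc1)(c1ccccc1)C(C)(C)C)C/C=C/C[C@H](C)C(=O)OC | intermediate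
30 | (2S,4E,7R,9E)-7-[(tert-butyldiphenylsilyl)oxy]-10-iodo-2-methyldeca-4,9-dienal | I/C=C/C[C@H](O[Si](c1ccccc1)(c1ccccc1)C(C)(C)C)C/C=C/C[C@H](C)C=O | intermediate
31 | tert-butyl 2-(diethoxyphosphoryl)acetate | CCOP(=O)(OCC)CC(=O)OC(C)(C)C | starting material
32 | tert-butyl 2-(diethoxyphosphoryl)-3-methoxypropanoate | CCOP(=O)(OCC)C(COC)C(=O)OC(C)(C)C | intermediate (not isolated)
33 | tert-butyl 2-(diethoxyphosphoryl)prop-2-enoate | CCOP(=O)(OCC)C(=C)C(=O)OC(C)(C)C | intermediate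
34 | potassium 1-(acetylsulfanyl)-3-tert-butoxy-2-(diethoxyphosphoryl)-3-oxopropan-2-ide | CCOP(=O)(OCC)[C-](CSC(C)=O)C(=O)OC(C)(C)C.[K+] | intermediate (not isolated)
35 | tert-butyl (2Z,4S,6E,9R,11E)-2-[(acetylsulfanyl)methyl]-9-[(tert-butyldiphenylsilyl)oxy]-12-iodo-4-methyldodeca-2,6,11-trienoate | I/C=C/C[C@H](O[Si](c1ccccc1)(c1ccccc1)C(C)(C)C)C/C=C/C[C@H](C)/C=C(\CSC(C)=O)C(=O)OC(C)(C)C | intermediate
36 | ethyl 3-bromo-2-oxopropanoate (ethyl bromopyruvate) | CCOC(=O)C(=O)CBr | starting material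
37 | sodium thiolate from 35 (SAc replaced by S− Na+) | I/C=C/C[C@H](O[Si](c1ccccc1)(c1ccccc1)C(C)(C)C)C/C=C/C[C@H](C)/C=C(\C[S-])C(=O)OC(C)(C)C.[Na+] | intermediate (not isolated)
38 | tert-butyl (2Z,4S,6E,9R,11E)-9-[(tert-butyldiphenylsilyl)oxy]-2-{[(3-ethoxy-2,3-dioxopropyl)sulfanyl]methyl}-12-iodo-4-methyldodeca-2,6,11-trienoate | I/C=C/C[C@H](O[Si](c1ccccc1)(c1ccccc1)C(C)(C)C)C/C=C/C[C@H](C)/C=C(\CSCC(=O)C(=O)OCC)C(=O)OC(C)(C)C | intermediate (not isolated)
39 | tert-butyl (3R,4S,5S)-4-[(2S,4E,7R,9E)-7-[(tert-butyldiphenylsilyl)oxy]-10-iododeca-4,9-dien-2-yl]-5-(2-ethoxy-2-oxoacetyl)thiolane-3-carboxylate | I/C=C/C[C@H](O[Si](c2ccccc2)(c2ccccc2)C(C)(C)C)C/C=C/C[C@H](C)[C@@H]1[C@@H](C(=O)C(=O)OCC)SC[C@H]1C(=O)OC(C)(C)C | intermediate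
40 | (3R,4S,5S)-4-[(2S,4E,7R,9E)-7-[(tert-butyldiphenylsilyl)oxy]-10-iododeca-4,9-dien-2-yl]-5-(2-ethoxy-2-oxoacetyl)thiolane-3-carboxylic acid | I/C=C/C[C@H](O[Si](c2ccccc2)(c2ccccc2)C(C)(C)C)C/C=C/C[C@H](C)[C@@H]1[C@@H](C(=O)C(=O)OCC)SC[C@H]1C(=O)O | intermediate
41 | enol ester of 13 (O4-acylated by acid 40) | I/C=C/C[C@H](O[Si](c1ccccc1)(c1ccccc1)C(C)(C)C)C/C=C/C[C@H](C)[C@@H]2[C@@H](C(=O)C(=O)OCC)SC[C@H]2C(=O)OC3=CC(=O)O[C@]34C[C@@H](C)C(C)=C[C@H]4C/C=C/B5OC(C)(C)C(C)(C)O5 | intermediate (not isolated)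
42 | ethyl 2-{(2S,3S,4R)-3-[(2S,4E,7R,9E)-7-[(tert-butyldiphenylsilyl)oxy]-10-iododeca-4,9-dien-2-yl]-4-({(5S,6R,9R)-4-hydroxy-8,9-dimethyl-2-oxo-6-[(2E)-3-(4,4,5,5-tetramethyl-1,3,2-dioxaborolan-2-yl)prop-2-en-1-yl]-1-oxaspiro[4.5]deca-3,7-dien-3-yl}carbonyl)thiolan-2-yl}-2-oxoacetate | I/C=C/C[C@H](O[Si](c1ccccc1)(c1ccccc1)C(C)(C)C)C/C=C/C[C@H](C)[C@@H]2[C@@H](C(=O)C(=O)OCC)SC[C@H]2C(=O)C3=C(O)[C@]4(OC3=O)C[C@@H](C)C(C)=C[C@H]4C/C=C/B5OC(C)(C)C(C)(C)O5 | intermediate
43 | 2-oxoacetic acid corresponding to ethyl ester 42 | I/C=C/C[C@H](O[Si](c1ccccc1)(c1ccccc1)C(C)(C)C)C/C=C/C[C@H](C)[C@@H]2[C@@H](C(=O)C(=O)O)SC[C@H]2C(=O)C3=C(O)[C@]4(OC3=O)C[C@@H](C)C(C)=C[C@H]4C/C=C/B5OC(C)(C)C(C)(C)O5 | intermediate (not isolated)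
44 | 11-O-(tert-butyldiphenylsilyl) ether of the target macrocycle (free 2-oxoacetic acid) | CC1=C[C@H]2C/C=C/C=C/C[C@H](O[Si](c4ccccc4)(c4ccccc4)C(C)(C)C)C/C=C/C[C@H](C)[C@@H]3[C@@H](C(=O)C(=O)O)SC[C@H]3C(=O)C3=C(O)[C@@]2(C[C@H]1C)OC3=O | intermediate
45 | target CNP0224658.3: 19-membered carbocycle through a 3-acyl spirotetronic acid (spiro S; ring CH R; ring CH(CH3) R), (6E,8E)-diene, (11R)-ol, (13E)-alkene, (16S)-methyl, all-trans (2'S,3'S,4'R)-thiolane bearing the 2-oxoacetic acid | CC1=C[C@H]2C/C=C/C=C/C[C@H](O)C/C=C/C[C@H](C)[C@@H]3[C@@H](C(=O)C(=O)O)SC[C@H]3C(=O)C3=C(O)[C@@]2(C[C@H]1C)OC3=O | target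

## Step count and weak points

Total: 22 steps. Longest linear sequence: 14 steps (from 14 through steps 8–15 and 17–22).

The three steps most likely to fail:

Step 18 (thiolane closure; control of C3' against a weak substrate bias). Fallback: the route leaves from aldehyde 30 and sets C3' intermolecularly instead. A Morita–Baylis–Hillman reaction with tert-butyl acrylate (DABCO, MeOH) gives tert-butyl (4S,6E,9R,11E)-9-[(tert-butyldiphenylsilyl)oxy]-3-hydroxy-12-iodo-4-methyl-2-methylidenedodeca-6,11-dienoate F3. Boc2O/DMAP converts it into its 3-O-tert-butoxycarbonyl carbonate F4. Ethyl 3-(acetylsulfanyl)-2-oxopropanoate F5, made from 36 and KSC(O)CH3, is then joined at the branched carbon by chiral Lewis-base allylic alkylation ((DHQD)2PHAL or (DHQ)2PHAL, whichever leads to the 3S series) to give tert-butyl (3S,4S,6E,9R,11E)-3-[1-(acetylsulfanyl)-3-ethoxy-2,3-dioxopropyl]-9-[(tert-butyldiphenylsilyl)oxy]-12-iodo-4-methyl-2-methylidenedodeca-6,11-dienoate F6. NaOEt/EtOH removes the acetyl group, the thiol closes the ring by 5-endo thia-Michael addition onto the acrylate with equilibration of C2' and C4', and the route rejoins at 39.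

Step 21 (19-membered ring closure by Suzuki coupling). Fallback: the route leaves from 40 and 13 and reverses the order of the two bond formations. An intermolecular Suzuki coupling under anhydrous fluoride activation (Pd(dppf)Cl2, CsF, dioxane) builds the diene first and gives the seco acid (tetronic acid with free C3, C19 carboxylic acid, ethyl keto ester) F7. This is cyclised at 1 mM by DCC/DMAP O-acylation and O-to-C acyl shift to the macrocyclic ethyl ester (ethyl ester of 44) F8. Saponification with Ba(OH)2 in THF/H2O rejoins the route at 44.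

Step 7 (one-flask Claisen/lactonisation on the hindered dioxolanone). Fallback: the route leaves from 12 and builds the tetronic acid stepwise. K2CO3/MeOH methanolysis gives methyl (1S,2R,5R)-1-hydroxy-4,5-dimethyl-2-[(2E)-3-(4,4,5,5-tetramethyl-1,3,2-dioxaborolan-2-yl)prop-2-en-1-yl]cyclohex-3-ene-1-carboxylate F1. Acetylation (Ac2O, DMAP, Et3N) gives the tertiary acetate methyl (1S,2R,5R)-1-(acetyloxy)-4,5-dimethyl-2-[(2E)-3-(4,4,5,5-tetramethyl-1,3,2-dioxaborolan-2-yl)prop-2-en-1-yl]cyclohex-3-ene-1-carboxylate F2. Dieckmann cyclisation (LiN(SiMe3)2, THF, −78 to 0 °C) rejoins the route at 13.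

## Further compounds

F1 | step 7 | methyl (1S,2R,5R)-1-hydroxy-4,5-dimethyl-2-[(2E)-3-(4,4,5,5-tetramethyl-1,3,2-dioxaborolan-2-yl)prop-2-en-1-yl]cyclohex-3-ene-1-carboxylate | COC(=O)[C@]1(O)C[C@@H](C)C(C)=C[C@H]1C/C=C/B2OC(C)(C)C(C)(C)O2
F2 | step 7 | methyl (1S,2R,5R)-1-(acetyloxy)-4,5-dimethyl-2-[(2E)-3-(4,4,5,5-tetramethyl-1,3,2-dioxaborolan-2-yl)prop-2-en-1-yl]cyclohex-3-ene-1-carboxylate | COC(=O)[C@]1(OC(C)=O)C[C@@H](C)C(C)=C[C@H]1C/C=C/B2OC(C)(C)C(C)(C)O2
F3 | step 18 | tert-butyl (4S,6E,9R,11E)-9-[(tert-butyldiphenylsilyl)oxy]-3-hydroxy-12-iodo-4-methyl-2-methylidenedodeca-6,11-dienoate (C3 epimers) | I/C=C/C[C@H](O[Si](c1ccccc1)(c1ccccc1)C(C)(C)C)C/C=C/C[C@H](C)C(O)C(=C)C(=O)OC(C)(C)C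
F4 | step 18 | 3-O-tert-butoxycarbonyl carbonate of F3 | I/C=C/C[C@H](O[Si](c1ccccc1)(c1ccccc1)C(C)(C)C)C/C=C/C[C@H](C)C(OC(=O)OC(C)(C)C)C(=C)C(=O)OC(C)(C)C
F5 | step 18 | ethyl 3-(acetylsulfanyl)-2-oxopropanoate | CCOC(=O)C(=O)CSC(C)=O
F6 | step 18 | tert-butyl (3S,4S,6E,9R,11E)-3-[1-(acetylsulfanyl)-3-ethoxy-2,3-dioxopropyl]-9-[(tert-butyldiphenylsilyl)oxy]-12-iodo-4-methyl-2-methylidenedodeca-6,11-dienoate | I/C=C/C[C@H](O[Si](c1ccccc1)(c1ccccc1)C(C)(C)C)C/C=C/C[C@H](C)[C@H](C(SC(C)=O)C(=O)C(=O)OCC)C(=C)C(=O)OC(C)(C)C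
F7 | step 21 | seco acid: (6E,8E)-diene formed; tetronic acid C3–H; thiolane C19 carboxylic acid; ethyl keto ester; C11 silyl ether | O=C1C=C(O)[C@]2(O1)C[C@@H](C)C(C)=C[C@H]2C/C=C/C=C/C[C@H](O[Si](c3ccccc3)(c3ccccc3)C(C)(C)C)C/C=C/C[C@H](C)[C@@H]3[C@@H](C(=O)C(=O)OCC)SC[C@H]3C(=O)O
F8 | step 21 | ethyl ester of macrocycle 44 | CC1=C[C@H]2C/C=C/C=C/C[C@H](O[Si](c4ccccc4)(c4ccccc4)C(C)(C)C)C/C=C/C[C@H](C)[C@@H]3[C@@H](C(=O)C(=O)OCC)SC[C@H]3C(=O)C3=C(O)[C@@]2(C[C@H]1C)OC3=O
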